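**The vessel.** The closed, stirred vessel holds starting material, second substrate and a trace of enzyme, which cycles through the first complex and the second complex. Each target costs one second substrate. Free enzyme can then spend one more second substrate to turn target into over-reaction product.

| flask | starting material | second substrate | free enzyme | remark | time |
|---|---|---|---|---|---|
| amber | 20 mM | 0.23 equiv | 0.023 mol% | run made earlier |  |
| green | 20 mM | 0.93 equiv | 0.023 mol% | run made earlier |  |
| spring | 20 mM | 0.250 equiv | 0.023 mol% |  | 3.0 h |
| winter | 20 mM | 0.500 equiv | 0.023 mol% |  | 3.0 h |
| noon | 20 mM | 1.00 equiv | 0.023 mol% |  | 3.0 h |
| autumn | 20 mM | 2.00 equiv | 0.023 mol% |  | 3.0 h |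
| summer | 20 mM | 4.00 equiv | 0.023 mol% |  | 3.0 h |

| run | time / min | target / % | starting material / % |
|---|---|---|---|
| amber | 10.0 | 11.4 | 88.9 |
| amber | 25.0 | 22.5 | 78.6 |
| amber | 50.0 | 22.9 | 76.3 |
| amber | 120 | 22.0 | 77.2 |
| green | 10.0 | 21.4 | 77.3 |
| green | 25.0 | 49.4 | 49.4 |
| green | 50.0 | 72.6 | 23.6 |
| green | 120 | 83.6 | 13.0 |

(scatter of a reading: 1 percentage point)

- reactions considered so far: second substrate + free enzyme + target -> free enzyme + over-reaction product; first complex -> loaded enzyme + first product; starting material + free enzyme <-> first complex; second complex -> free enzyme + target; second substrate + loaded enzyme <-> second complex
- "hardly changes" means that all values lie within two and a half points (for a concentration: within two and a half percent of the largest)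
- a step back or a flat step of under half a point counts as no turn

* amount of target at the end, in percent of the starting material charged for spring, winter, noon, autumn, summer, in this order
* how that number moves from the first to the last of them (falls all the way / falls, then rises / rises all the way / hardly changes / rises, then falls)

**Fastest rung.** Green reaches a target fraction of 49.4% at 25.0 min, so the whole charge needs about 50.6 min at that pace. With a loading of 0.023 mol%, one enzyme cycle takes about 0.0116 min, far shorter than the filling. The enzyme forms therefore follow the slowly moving charges.

**Middle rung.** Amber, charged with 0.23 equiv, reads 22.5% of target at 25.0 min and 22.0% at 120 min. Second substrate is the limiting reagent in amber, and its target fraction stays close to that charge.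

**Slowest rung.** Green's balance lacks 3.40% at 120 min. Each fraction converted takes one second substrate, and each fraction lost takes one more, so the readings give the second substrate standing at each time. Target times second substrate, summed over time, comes to 11.1 min. The ratio is the erosion constant, the fraction of target lost per minute for each equivalent of second substrate standing: 0.00307 min⁻¹. One equivalent then gives a target life of 326 min, longer than the filling. This is a rough reading, with a scatter of 1 percentage point on each value. Free enzyme takes part in the erosion, and green's catalyst can also stand in other forms, which leaves this reading uncertain for a flask with another share of free enzyme.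

**Own reckoning.** At green's pace, erosion has about 129 min after filling. In autumn, once the starting material has reacted, second substrate and target stand equal in equivalents, so target falls as one over one plus the constant times time, giving an estimate of 71.6%. Summer keeps a larger excess, and the same law gives an estimate of 35.5%. Spring and winter should follow their charges. Noon should stand near green's 83.6%, above both estimates.

**The forecast.** The forecast gives 24.5%, 49%, 87%, 62% and 28%, so the row rises, then falls, lower than these estimates at the last two points, and of those two it says “These last two are uncertain.”

**The result.** The flasks give 24.9%, 48.6%, 84.5%, 22.9% and 0.103%, so the row rises, then falls.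

    second substrate + free enzyme + target → free enzyme + over-reaction product (k = 2.50 × 10⁵ M⁻² min⁻¹)
    first complex → loaded enzyme + first product (k = 820 min⁻¹)
    starting material + free enzyme ⇌ first complex (K = 29.0 M⁻¹, k = 1.20 × 10⁵ M⁻¹ min⁻¹)
    second complex → free enzyme + target (k = 280 min⁻¹)
    second substrate + loaded enzyme ⇌ second complex (K = 94.0 M⁻¹, k = 45000 M⁻¹ s⁻¹)

**Autumn's clock.** Autumn ends with 0.229 equivalents of second substrate beside a target fraction of 22.9%. Put through the same law over 129 min, that target gives a constant of 0.0260 min⁻¹, which is 8.47 times green's 0.00307 min⁻¹. With autumn's constant, the law reckons summer's target at 0.0793%, and summer holds 0.103%.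

The earlier runs and the new flask come from a simulation from invented constants.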